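**Retrosynthetic overview**

1. Target ⇐ one-pot ring transformation of a 2,3-disubstituted γ-pyrone: O-methylation to a 4-methoxypyrylium, attack of the side-chain secondary OH on the pyrylium α-carbon (closes the dihydrofuran), electrocyclic opening of the 2H-pyran to a methoxy dienal, then intramolecular aldol of the side-chain ketone onto that aldehyde (closes the cyclohexadiene, sets C6/C7). The pyran oxygen ends as the C6 hydroxyl and the pyrone carbonyl oxygen as the C4 OMe.
2. Acyl-bearing γ-pyrone ⇐ lateral acylation of the 2-methyl-γ-pyrone with the Weinreb amide of 3-phenylpropanoic acid.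
3. 2-Methyl-γ-pyrone ⇐ conjugate addition of 6-methoxyhex-5-ene-2,4-dione to an o-quinone methide released by fluoride from a silyl-protected aryl epoxide (sets C3 next to C2), then acid closure to the pyrone.
4. Epoxide ⇐ Shi epoxidation (sets C2) of the Heck product from the silylated iodophenol ester and 2-methylbut-3-en-2-ol; diketone ⇐ 4-methoxybut-3-en-2-one + acetyl chloride.
5. Ring order: temporary γ-pyrone (step 5), then dihydrofuran and cyclohexadiene together in step 7 while the pyran ring is cut open.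

Assumption: the L-fructose-derived (ent-)Shi ketone, CsF and Weinreb amide 12 are bought as such; centres that are stereolabile and erased in the same pot (the diketone CH of 10, the ketal carbon of 15) are left undefined in the SMILES.

**Route**

Step 1
Reactants: 1 methyl 4-hydroxy-3-iodobenzoate
Product: 2 methyl 3-iodo-4-[(triisopropylsilyl)oxy]benzoate
Conditions: i-Pr3SiCl, imidazole, DMF, 23 °C
Reagents that add atoms: triisopropylsilyl chloride, CC(C)[Si](Cl)(C(C)C)C(C)C
Why: Imidazole-promoted O-silylation masks the phenol so that the Heck and dioxirane steps never see a phenoxide and fluoride can later trigger quinone methide formation; no stereocentre is involved.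

Step 2
Reactants: 2 methyl 3-iodo-4-[(triisopropylsilyl)oxy]benzoate; 3 2-methylbut-3-en-2-ol
Product: 4 methyl 3-[(1E)-3-hydroxy-3-methylbut-1-en-1-yl]-4-[(triisopropylsilyl)oxy]benzoate
Conditions: Pd(OAc)2 (5 mol%), P(o-tol)3 (10 mol%), Et3N, MeCN, 80 °C
Reagents that add atoms: none
Why: Mizoroki–Heck reaction: syn-carbopalladation at the unsubstituted alkene carbon and syn-β-hydride elimination give the (E)-styrene, and the tertiary carbinol cannot isomerise to a ketone.

Step 3
Reactants: 4 methyl 3-[(1E)-3-hydroxy-3-methylbut-1-en-1-yl]-4-[(triisopropylsilyl)oxy]benzoate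
Product: 5 methyl 3-[(2S,3R)-3-(2-hydroxypropan-2-yl)oxiran-2-yl]-4-[(triisopropylsilyl)oxy]benzoate
Conditions: L-fructose-derived Shi ketone (30 mol%), KHSO5 (as 2KHSO5·KHSO4·K2SO4), K2CO3, Bu4NHSO4, MeCN–CH2(OMe)2–H2O, pH 10.5, 0 °C
Reagents that add atoms: potassium peroxymonosulfate KHSO5, [K+].[O-]S(=O)(=O)OO
Why: Shi asymmetric epoxidation: the chiral dioxirane transfers oxygen to the trans alkene through a spiro transition state, stereospecifically and on the face that gives the (2S,3R) epoxide (the D-fructose ketone gives the opposite face, as with trans-β-methylstyrene), which fixes the future C-2 oxygen stereocentre.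

Step 4
Reactants: 6 (3E)-4-methoxybut-3-en-2-one; 7 acetyl chloride
Product: 8 (5E)-6-methoxyhex-5-ene-2,4-dione
Conditions: LiN(SiMe3)2 (2.1 equiv), THF, −78 °C; then AcOH
Reagents that add atoms: none
Why: Claisen-type C-acylation of the kinetic lithium enolate of the methyl ketone; the second equivalent of base stores the more acidic 1,3-diketone as its enolate and the β-methoxyvinyl side has no enolisable position.

Step 5
Reactants: 5 methyl 3-[(2S,3R)-3-(2-hydroxypropan-2-yl)oxiran-2-yl]-4-[(triisopropylsilyl)oxy]benzoate; 8 (5E)-6-methoxyhex-5-ene-2,4-dione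
Product: 11 methyl 3-[(1R,2R)-2,3-dihydroxy-3-methyl-1-(2-methyl-4-oxo-4H-pyran-3-yl)butyl]-4-hydroxybenzoate, via o-quinone methide alkoxide 9 (not isolated), via Michael adduct 10 (not isolated)
Conditions: CsF, DMF, 0 → 23 °C; then CF3CO2H, CH2Cl2, 0 °C
Reagents that add atoms: none
Why: Fluoride frees the phenoxide, which opens the benzylic epoxide C–O bond to an o-quinone methide without touching the C-2 oxygen centre; the cesium enolate of 8 adds through its only doubly activated carbon anti to the bulky hydroxyisopropyl group in the A(1,3)-minimised conformer (sets the benzylic 1R centre by 1,2-induction), and acid closes the enol oxygen onto the β-methoxy enone with loss of methanol (Michael addition of a 1,3-dicarbonyl to an o-quinone methide, then γ-pyrone cyclocondensation).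

Step 6
Reactants: 11 methyl 3-[(1R,2R)-2,3-dihydroxy-3-methyl-1-(2-methyl-4-oxo-4H-pyran-3-yl)butyl]-4-hydroxybenzoate; 12 N-methoxy-N-methyl-3-phenylpropanamide
Product: 13 methyl 3-[(1R,2R)-2,3-dihydroxy-3-methyl-1-[4-oxo-2-(2-oxo-4-phenylbutyl)-4H-pyran-3-yl]butyl]-4-hydroxybenzoate
Conditions: LiN(SiMe3)2 (4.2 equiv), THF–DMPU, −78 → −40 °C; then 1 M HCl
Reagents that add atoms: none
Why: After the three OH groups are deprotonated, lateral metalation of the pyrone 2-methyl group gives the most basic, carbon-centred anion, which is acylated by the Weinreb amide through a chelated tetrahedral intermediate that releases the ketone only on work-up (Claisen-type acylation of a laterally lithiated γ-pyrone); the two stereocentres are not acidic and stay untouched.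

Step 7
Reactants: 13 methyl 3-[(1R,2R)-2,3-dihydroxy-3-methyl-1-[4-oxo-2-(2-oxo-4-phenylbutyl)-4H-pyran-3-yl]butyl]-4-hydroxybenzoate
Product: 17 methyl 4-hydroxy-3-[(2R,3R,6R,7R)-6-hydroxy-2-(2-hydroxypropan-2-yl)-4-methoxy-7-(3-phenylpropanoyl)-2,3,6,7-tetrahydro-1-benzofuran-3-yl]benzoate, via pyrylium triflate 14 (not isolated), via fused 2H-pyran ketal 15 (not isolated), via dienal 16 (not isolated)
Conditions: MeOTf (1.1 equiv), 2,6-di-tert-butyl-4-methylpyridine, CH2Cl2, −20 → 0 °C; then MgBr2·OEt2, i-Pr2NEt, −40 → −10 °C; pH 7 buffer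
Reagents that add atoms: methyl trifluoromethanesulfonate, COS(=O)(=O)C(F)(F)F
Why: Proposed new method: the pyrone carbonyl oxygen, the most nucleophilic site, is methylated to a 4-methoxypyrylium, the secondary hydroxyl adds 5-exo to the substituted α-carbon, and the resulting 2H-pyran ketal opens by retro-oxa-6π electrocyclisation to the dienal with CHO cis to the furan carbon (pyran oxygen becomes aldehyde oxygen); MgBr2/amine soft enolisation of the ketone then closes the carbocycle by intramolecular aldol (equivalent to disrotatory 6π closure of the trienolate) with magnesium chelating aldehyde and enolate oxygens so that OH and acyl end cis, while bridging to the C-2 hydroxyisopropyl oxygen is expected to favour the face that gives (6R,7R); the closest known reactions are pseudobase ring-opening of pyrylium salts, the pyrylium-to-arene ring transformation with carbanions (which passes through the same kind of cyclohexadienol before losing water) and MgBr2·OEt2/i-Pr2NEt soft-enolisation aldol chemistry.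

**Compound list**

1 | methyl 4-hydroxy-3-iodobenzoate | COC(=O)c1ccc(O)c(I)c1 | starting material
2 | methyl 3-iodo-4-[(triisopropylsilyl)oxy]benzoate | COC(=O)c1ccc(O[Si](C(C)C)(C(C)C)C(C)C)c(I)c1 | intermediate
3 | 2-methylbut-3-en-2-ol | CC(C)(O)C=C | starting material
4 | methyl 3-[(1E)-3-hydroxy-3-methylbut-1-en-1-yl]-4-[(triisopropylsilyl)oxy]benzoate | COC(=O)c1ccc(O[Si](C(C)C)(C(C)C)C(C)C)c(/C=C/C(C)(C)O)c1 | intermediate
5 | methyl 3-[(2S,3R)-3-(2-hydroxypropan-2-yl)oxiran-2-yl]-4-[(triisopropylsilyl)oxy]benzoate | COC(=O)c1ccc(O[Si](C(C)C)(C(C)C)C(C)C)c(c1)[C@@H]2O[C@H]2C(C)(C)O | intermediate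
6 | (3E)-4-methoxybut-3-en-2-one | CO/C=C/C(C)=O | starting material
7 | acetyl chloride | CC(Cl)=O | starting material
8 | (5E)-6-methoxyhex-5-ene-2,4-dione | CO/C=C/C(=O)CC(C)=O | intermediate
9 | cesium salt of methyl (3E)-3-[(2R)-3-hydroxy-3-methyl-2-oxidobutylidene]-4-oxocyclohexa-1,5-diene-1-carboxylate (o-quinone methide alkoxide) | COC(=O)C1=CC(=C/[C@@H]([O-])C(C)(C)O)\C(=O)C=C1.[Cs+] | intermediate
10 | methyl 3-[(1S,2R)-2,3-dihydroxy-1-[(5E)-6-methoxy-2,4-dioxohex-5-en-3-yl]-3-methylbutyl]-4-hydroxybenzoate (diketone CH stereolabile) | COC(=O)c1ccc(O)c(c1)[C@H](C(C(C)=O)C(=O)/C=C/OC)[C@@H](O)C(C)(C)O | intermediate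
11 | methyl 3-[(1R,2R)-2,3-dihydroxy-3-methyl-1-(2-methyl-4-oxo-4H-pyran-3-yl)butyl]-4-hydroxybenzoate | COC(=O)c1ccc(O)c(c1)[C@H](C2=C(C)OC=CC2=O)[C@@H](O)C(C)(C)O | intermediate
12 | N-methoxy-N-methyl-3-phenylpropanamide | CON(C)C(=O)CCc1ccccc1 | starting material
13 | methyl 3-[(1R,2R)-2,3-dihydroxy-3-methyl-1-[4-oxo-2-(2-oxo-4-phenylbutyl)-4H-pyran-3-yl]butyl]-4-hydroxybenzoate | COC(=O)c1ccc(O)c(c1)[C@H](C2=C(CC(=O)CCc3ccccc3)OC=CC2=O)[C@@H](O)C(C)(C)O | intermediate
14 | 3-[(1R,2R)-2,3-dihydroxy-1-[2-hydroxy-5-(methoxycarbonyl)phenyl]-3-methylbutyl]-4-methoxy-2-(2-oxo-4-phenylbutyl)pyrylium trifluoromethanesulfonate | COC(=O)c1ccc(O)c(c1)[C@H](c2c(CC(=O)CCc3ccccc3)[o+]ccc2OC)[C@@H](O)C(C)(C)O.[O-]S(=O)(=O)C(F)(F)F | intermediate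
15 | methyl 4-hydroxy-3-[(2R,3R)-2-(2-hydroxypropan-2-yl)-4-methoxy-7a-(2-oxo-4-phenylbutyl)-3,7a-dihydro-2H-furo[2,3-b]pyran-3-yl]benzoate (both 7a epimers) | COC(=O)c1ccc(O)c(c1)[C@@H]1C2=C(OC)C=COC2(CC(=O)CCc3ccccc3)O[C@H]1C(C)(C)O | intermediate
16 | methyl 4-hydroxy-3-[(2R,3R)-2-(2-hydroxypropan-2-yl)-4-[(1E)-1-methoxy-3-oxoprop-1-en-1-yl]-5-(2-oxo-4-phenylbutyl)-2,3-dihydrofuran-3-yl]benzoate | COC(=O)c1ccc(O)c(c1)[C@@H]1C(/C(OC)=C\C=O)=C(CC(=O)CCc2ccccc2)O[C@H]1C(C)(C)O | intermediate
17 | methyl 4-hydroxy-3-[(2R,3R,6R,7R)-6-hydroxy-2-(2-hydroxypropan-2-yl)-4-methoxy-7-(3-phenylpropanoyl)-2,3,6,7-tetrahydro-1-benzofuran-3-yl]benzoate | COC(=O)c1ccc(O)c([C@@H]2C3=C(O[C@H]2C(C)(C)O)[C@H](C(=O)CCc2ccccc2)[C@H](O)C=C3OC)c1 | target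

**Step count and risks**

Total steps: 7. Longest linear sequence: 6 (steps 1, 2, 3, 5, 6, 7); step 4 is the side branch.

The three steps most likely to fail:

Step 7 is the largest risk. The phenol or the tertiary OH could add to the pyrylium instead of the secondary OH. The facial selectivity of the aldol relative to C2/C3 is remote and may be modest; the cis C6/C7 relationship is the more secure part. The product is one dehydration away from an aromatic benzofuran, so work-up must stay neutral and silica must be amine-deactivated. Diastereomers would be separated, and wrong isomers re-equilibrated through retro-aldol to 16. The fallback sets out from 13 and replaces the amine-mediated enolisation by a reductive, irreversible enolate generation. NBS brominates the doubly activated CH2 to give methyl 3-[(1R,2R)-1-[2-(1-bromo-2-oxo-4-phenylbutyl)-4-oxo-4H-pyran-3-yl]-2,3-dihydroxy-3-methylbutyl]-4-hydroxybenzoate F4. MeOTf with 2,6-di-tert-butyl-4-methylpyridine takes it through the same pyrylium opening to methyl 3-[(2R,3R)-5-(1-bromo-2-oxo-4-phenylbutyl)-2-(2-hydroxypropan-2-yl)-4-[(1E)-1-methoxy-3-oxoprop-1-en-1-yl]-2,3-dihydrofuran-3-yl]-4-hydroxybenzoate F5, which is isolated. SmI2 in THF at −78 °C then forms a trivalent-samarium enolate that adds to the aldehyde in a chelated intramolecular Reformatsky reaction, and the route comes back at 17.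

Step 5 is the second risk. The epoxide may isomerise to a benzyl ketone before the quinone methide is trapped, diketone 8 may close to 2-methylpyranone on its own, and the C-1 selectivity rests on a steric model. The fallback sets out from 5 and builds the pyrone by a ring switch instead. CsF with the robust donor pentane-2,4-dione, then TsOH, gives the classical formal [3+2] product methyl 3-[(2R,3R)-4-acetyl-2-(2-hydroxypropan-2-yl)-5-methyl-2,3-dihydrofuran-3-yl]-4-hydroxybenzoate F1. Kinetic enolisation of the acetyl group with LiN(i-Pr)2 and formylation with HCO2Et gives methyl 4-hydroxy-3-[(2R,3R)-4-[(2Z)-3-hydroxyprop-2-enoyl]-2-(2-hydroxypropan-2-yl)-5-methyl-2,3-dihydrofuran-3-yl]benzoate F2. CF3CO2H then lets the enol oxygen add to the furan C-5 and expel the side-chain oxygen, and the route comes back at 11.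

Step 6 is the third risk. The tetra-anion may be poorly soluble, and the C-2 alkoxide could add to the pyrone before the methyl group is metalated. The fallback sets out from 11 and avoids strong base. Me3SiOTf/Et3N silylates all four oxygens and deprotonates the activated methyl group to give methyl 3-[(1R,2R)-3-methyl-1-{2-methylidene-4-[(trimethylsilyl)oxy]-2H-pyran-3-yl}-2,3-bis[(trimethylsilyl)oxy]butyl]-4-[(trimethylsilyl)oxy]benzoate F3. This silyl anhydrobase is C-acylated at the exocyclic carbon by 3-phenylpropanoyl chloride (ZnBr2 catalyst, Mukaiyama-type), and K2CO3/MeOH removes the silyl groups, so the route comes back at 13.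

**Further compounds**

F1 | step 5 | methyl 3-[(2R,3R)-4-acetyl-2-(2-hydroxypropan-2-yl)-5-methyl-2,3-dihydrofuran-3-yl]-4-hydroxybenzoate | COC(=O)c1ccc(O)c(c1)[C@@H]1C(C(C)=O)=C(C)O[C@H]1C(C)(C)O
F2 | step 5 | methyl 4-hydroxy-3-[(2R,3R)-4-[(2Z)-3-hydroxyprop-2-enoyl]-2-(2-hydroxypropan-2-yl)-5-methyl-2,3-dihydrofuran-3-yl]benzoate | COC(=O)c1ccc(O)c(c1)[C@@H]1C(C(=O)/C=C\O)=C(C)O[C@H]1C(C)(C)O
F3 | step 6 | methyl 3-[(1R,2R)-3-methyl-1-{2-methylidene-4-[(trimethylsilyl)oxy]-2H-pyran-3-yl}-2,3-bis[(trimethylsilyl)oxy]butyl]-4-[(trimethylsilyl)oxy]benzoate | COC(=O)c1ccc(O[Si](C)(C)C)c(c1)[C@H](C2=C(O[Si](C)(C)C)C=COC2=C)[C@@H](O[Si](C)(C)C)C(C)(C)O[Si](C)(C)C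
F4 | step 7 | methyl 3-[(1R,2R)-1-[2-(1-bromo-2-oxo-4-phenylbutyl)-4-oxo-4H-pyran-3-yl]-2,3-dihydroxy-3-methylbutyl]-4-hydroxybenzoate | COC(=O)c1ccc(O)c(c1)[C@H](C2=C(C(Br)C(=O)CCc3ccccc3)OC=CC2=O)[C@@H](O)C(C)(C)O
F5 | step 7 | methyl 3-[(2R,3R)-5-(1-bromo-2-oxo-4-phenylbutyl)-2-(2-hydroxypropan-2-yl)-4-[(1E)-1-methoxy-3-oxoprop-1-en-1-yl]-2,3-dihydrofuran-3-yl]-4-hydroxybenzoate | COC(=O)c1ccc(O)c(c1)[C@@H]1C(/C(OC)=C\C=O)=C(C(Br)C(=O)CCc2ccccc2)O[C@H]1C(C)(C)O
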